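## The problem

The target 13 is (2S)-8-[(2S)-2-hydroxy-3-methylbut-3-en-1-yl]-5,7-dimethoxyflavanone. Its benzene ring A carries five substituents (the C4 acyl carbon on C4a, OMe on C5 and C7, the side chain on C8, O1 on C8a) and is fused to the dihydropyranone ring C, which bears phenyl at C2. Ring A is a phloroglucinol whose three oxygens are all different and whose carbon chain sits on C8, not C6, so a route from a symmetrical arene must make these distinctions by selective substitution. The stereocentres C2 (S) and C2'' (S) are five bonds apart across an aromatic carbon; neither can control the other, and each needs its own source. C2 is a benzylic ether β to the C4 ketone: base opens ring C to the 2'-hydroxychalcone and closes it again, so C2 must be set last and under mild conditions. The side chain is a secondary allylic alcohol beside a 1,1-disubstituted alkene, which rules out hydrogenation, strong acid and any activation of that hydroxyl near the free phenol. The enabling feature is the oxygen pattern of ring A: oxygen on the alternate carbons C5, C7 and C8a with the C4 acyl carbon on C4a is the pattern of a folded tetraketide whose carboxyl end is C8a. Ring A can therefore be closed by a Claisen condensation between C4a and C8a of an open chain in which C5–O and C7–O are already methyl enol ethers and C8 already carries its side chain. Because the C2'' oxygen is γ to that carboxyl carbon, the carboxyl end can be a γ-lactone whose ring oxygen is the leaving group.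

## Retrosynthesis

**O1–C2.** Cutting this bond turns 13 into the 2'-hydroxychalcone 12, an isomer of the target, and removes ring C and the labile C2 centre together. The neighbouring cuts (C2–phenyl by arylation of a chromone, or C4–C4a by acylation) would need ring A complete with its side chain. The forward reaction is a 6-endo-trig oxa-Michael addition under catalyst control, since C2'' is too remote to bias it. If selectivity is imperfect, the C2 epimers are diastereomers and can be separated and recycled.

**C4a–C8a.** Ring A of 12 is cut at the one ring bond whose formation is the Claisen folding of a linear tetraketide. The aldol mode of folding (C8 onto C4) would give a resorcylic ester, and cuts that keep ring A bring back the C6/C8 choice and the three-oxygen problem. In precursor 11 the C5 and C7 oxygens are methyl enol ethers, so both methyl groups are placed before the ring exists. The carboxyl carbon C8a is tied to the C2'' oxygen as a γ-lactone: its carbonyl oxygen becomes the free C8a hydroxyl and the side-chain alkoxide leaves. An acyclic methyl ester with a silyl ether at C2'' would allow the same closure. The lactone saves a protection and a deprotection, is the better acyl acceptor, and makes 11, 12 and 13 isomers. The forward step must form C4a–C8a from the only enolisable position. It needs C8a and C6 cis on the C7=C8 bond and C7 and C4a cis on the C5=C6 bond, or equilibration to that geometry in the anion. Precursor 11 has no carbocycle and only the C2'' stereocentre.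

**C4–C4a.** 11 is cut into the triketide lactone 9 and the cinnamoyl donor 10. The whole C2–C3–C4–phenyl unit then comes from one commercial reagent, and the nucleophile reacts through its terminal methyl group (the future C4a). Introducing the cinnamoyl group earlier would carry an acidic methylene and an enone through two enolate steps. Introducing it after aromatisation would be a Friedel–Crafts acylation with a choice between C4a and C6. The forward reaction is acylation of a trienolate at its far end; a Weinreb amide is chosen so that the ketone of 11 is not released before the quench.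

**C7–OMe and C7–C8.** Cutting the O–methyl bond at C7 of 9 gives the β-keto lactone 8, whose only acidic position is C8. Cutting C7–C8 then gives lactone 4 and acid chloride 7. 7 brings C4a, C5, C6, C7 and the C5 methyl ether in one piece and comes from commercial ester 5 through acid 6. Building the same chain by two acetate additions, each followed by O-methylation, costs two more steps and passes through a δ-keto enoate that can close to a 2-pyrone. The forward reactions are a crossed Claisen acylation of a lactone enolate and an O-methylation of a β-dicarbonyl enolate.

**The isopropenyl group.** Lactone 4 holds C8a, C8, C1'', C2'' and the isopropenyl group, with C2'' as its only stereocentre. Cutting the C3''=CH2 bond gives ketone 3. Cutting the C3''–CH3 bond leads through acid chloride 2 to acid 1, which is commercial in the (S) form. No bond to the stereocentre is broken, and the descriptor stays S because carboxyl, acetyl and isopropenyl all rank between O and CH2. An asymmetric reduction of an enone, or alkylation with a β-silyloxy iodide, would be longer or less secure. The forward steps must make the ketone without opening the lactone and methylenate it without epimerising the α-acyloxy ketone.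

## Roads not taken

**Alternative 1:** The cut is C4–C4a, made after O1–C2 has been set by etherification of a phenol with a chiral 3-hydroxy-3-phenylpropanoate. In the key step (S)-3-(2-allyl-3,5-dimethoxyphenoxy)-3-phenylpropanoic acid A2 is activated with (CF3CO)2O and the mixed anhydride acylates C4a, giving (2S)-8-allyl-5,7-dimethoxyflavanone A1.
- Merits: C2 is fixed by a stereospecific substitution before ring C exists, the electron-rich ring acylates readily, and closure can only occur at C4a because C8 is blocked. For C2 this road is more secure than the chosen plan.
- Weak points: A1 carries only an allyl group. Turning it into the side chain needs oxidative cleavage to an enolisable arylacetaldehyde and a reagent-controlled isopropenyl addition in the presence of the C4 ketone and the base-labile C2 centre. The benzylic aryl ether of A2 can ionise or eliminate under the acidic closure.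
- Comparison: the chosen plan sets against the better C2 control a side chain that is complete and enantiopure from the chiral pool before ring A exists, fewer steps after ring formation, and C2 epimers that are separable diastereomers.

**Alternative 2:** The cuts are C4a–C4, C4–C3 and O1–C2. In the key step the iodophenol A4, CO and phenylacetylene A5 are joined with PdCl2(PPh3)2 (divalent palladium, reduced in the flask to the zerovalent catalyst) and Et2NH. The phenol then adds to the ynone to give 8-[(2S)-2-(tert-butyldimethylsilyloxy)-3-methylbut-3-en-1-yl]-5,7-dimethoxyflavone A3.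
- Merits: highly convergent, and every bond-forming event is known chemistry, which the folding of the chosen plan is not.
- Weak points: A3 is a flavone, so C2 must be created by enantioselective reduction of C2=C3 without touching the 1,1-disubstituted alkene; hydrogenation cannot do this. The iodide of A4 is flanked by OH and OMe on an electron-rich ring, and 5-exo closure to an aurone competes. A4 itself needs regiocontrolled substitution of a phloroglucinol ring, the problem the chosen plan avoids.
- Comparison: carbon–carbon bond formation is surer here. The chosen plan offers a ring A whose substitution pattern follows from the chain and a final closure that reaches the flavanone oxidation level directly.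

**Alternative 3:** The cut is C3–C4, with C2–H formed in the same step. The salicylaldehyde 1-phenylvinyl ether A7 would undergo intramolecular hydroacylation with [Rh(cod)2]BF4 and a chiral bisphosphine (monovalent rhodium) to give the silyl-protected flavanone A6.
- Merits: C2 is set irreversibly in the ring-forming step, with no chalcone equilibrium, and A6 is one deprotection from 13. If it worked it would control C2 better than the last step of the chosen plan.
- Weak points: closure of a six-membered ketone onto a 1,1-disubstituted enol ether is not established, and decarbonylation of the hindered, electron-rich aldehyde competes. The isopropenyl group is a second alkene for the rhodium hydride. A7 needs both a hindered aryl vinyl ether and a fully substituted benzaldehyde made by arene substitution.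
- Comparison: this road stacks two unproven features on a substrate that is itself long to make. The chosen plan has one unproven step, reached in six steps from commercial materials.

Key step: step 7

Assumption: enol ethers 9 and 11 are drawn as the (E,E) isomers that can fold; other geometrical isomers from steps 5 and 6 are expected to converge in the anion of step 7. The thiourea pseudoenantiomer that furnishes the 2S series in step 8 is the one used.

## Route

Step 1
Reactants: 1 (S)-5-oxotetrahydrofuran-2-carboxylic acid
Product: 3 (S)-5-acetyldihydrofuran-2(3H)-one, via (S)-5-oxotetrahydrofuran-2-carbonyl chloride 2 (not isolated)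
Conditions: (COCl)2, cat. DMF, CH2Cl2, 0 → 25 °C; evaporate; Me2CuLi, Et2O, −78 °C
Reagents that add atoms: oxalyl chloride, ClC(=O)C(=O)Cl (chlorine of 2); lithium dimethylcuprate, [Li+].C[Cu-]C (methyl group of 3)
Why: Acid chloride formation followed by acyl substitution with a Gilman cuprate, which stops at the ketone and leaves the lactone alone; no base is present that could enolise the acid chloride or the α-acyloxy ketone, so the stereocentre is carried through.

Step 2
Reactants: 3 (S)-5-acetyldihydrofuran-2(3H)-one
Product: 4 (S)-5-(prop-1-en-2-yl)dihydrofuran-2(3H)-one
Conditions: Zn, CH2Br2, TiCl4, THF–CH2Cl2, 0 → 25 °C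
Reagents that add atoms: dibromomethane, BrCBr
Why: Takai–Lombardo methylenation; the non-basic zinc–titanium methylene reagent converts enolisable ketones in the presence of lactones and does not epimerise the oxygen-bearing α-carbon, which a phosphorus ylide might.

Step 3
Reactants: 5 methyl (E)-3-methoxybut-2-enoate
Product: 6 (E)-3-methoxybut-2-enoic acid
Conditions: NaOH, H2O–MeOH, 60 °C; then HCl to pH 2–3, 0 °C
Reagents that add atoms: sodium hydroxide, [Na+].[OH-] (one carboxyl oxygen)
Why: Saponification of a β-alkoxy enoate, which is stable to aqueous base; cold, brief acidification avoids hydrolysis of the enol ether.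

Step 4
Reactants: 4 (S)-5-(prop-1-en-2-yl)dihydrofuran-2(3H)-one; 6 (E)-3-methoxybut-2-enoic acid
Product: 8 (5S)-3-[(E)-3-methoxybut-2-enoyl]-5-(prop-1-en-2-yl)dihydrofuran-2(3H)-one, via (E)-3-methoxybut-2-enoyl chloride 7 (not isolated)
Conditions: 6, (COCl)2, cat. DMF, CH2Cl2, 0 → 25 °C, evaporate; 4, LiN(SiMe3)2 (2.1 equiv), THF, −78 °C, then 7; AcOH
Reagents that add atoms: oxalyl chloride, ClC(=O)C(=O)Cl (chlorine of 7, lost again on acylation)
Why: Crossed Claisen acylation of a lactone lithium enolate with an acid chloride, which goes to carbon for ester enolates; the second equivalent of base takes the acidic proton of 8 as it forms, and C5 of the lactone is remote from the enolate, so 8 should form as a mixture of C3 epimers and enol.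

Step 5
Reactants: 8 (5S)-3-[(E)-3-methoxybut-2-enoyl]-5-(prop-1-en-2-yl)dihydrofuran-2(3H)-one
Product: 9 (3E,5S)-3-[(2E)-1,3-dimethoxybut-2-en-1-ylidene]-5-(prop-1-en-2-yl)dihydrofuran-2(3H)-one
Conditions: KN(SiMe3)2, THF–DMPU, −78 °C; Me2SO4, −78 → 0 °C
Reagents that add atoms: dimethyl sulfate, COS(=O)(=O)OC
Why: O-alkylation of a β-keto lactone enolate under hard conditions (potassium counter-ion, dipolar aprotic co-solvent, dimethyl sulfate), the standard way to β-methoxyacrylates; C-methylation would have to build a quaternary ring carbon, and the exocyclic double-bond geometry need not be controlled (see step 7).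

Step 6
Reactants: 9 (3E,5S)-3-[(2E)-1,3-dimethoxybut-2-en-1-ylidene]-5-(prop-1-en-2-yl)dihydrofuran-2(3H)-one; 10 N-methoxy-N-methylcinnamamide
Product: 11 (3E,5S)-3-[(2E,6E)-1,3-dimethoxy-5-oxo-7-phenylhepta-2,6-dien-1-ylidene]-5-(prop-1-en-2-yl)dihydrofuran-2(3H)-one
Conditions: LiN(iPr)2 (1.05 equiv), THF, −78 °C; 10, −78 → −50 °C; AcOH, −78 °C
Reagents that add atoms: none
Why: Terminal acylation of the lithium trienolate of a 3,5-dialkoxy-2,4-dienoate, the open-chain counterpart of the side-chain acylation of metallated 4-methoxy-6-methyl-2-pyrone; the α-carbon is fully substituted and the γ-carbon flanked by two alkoxy-bearing carbons, so the methyl terminus should react. The Weinreb amide holds the product as a chelated adduct until the cold quench, so the acidic methylene of 11 is not exposed to base.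

Step 7
Reactants: 11 (3E,5S)-3-[(2E,6E)-1,3-dimethoxy-5-oxo-7-phenylhepta-2,6-dien-1-ylidene]-5-(prop-1-en-2-yl)dihydrofuran-2(3H)-one
Product: 12 (E)-1-{2-hydroxy-3-[(2S)-2-hydroxy-3-methylbut-3-en-1-yl]-4,6-dimethoxyphenyl}-3-phenylprop-2-en-1-one
Conditions: LiN(SiMe3)2 (2.2 equiv), THF (0.02 M), −78 → 25 °C; AcOH, −78 °C
Reagents that add atoms: none
Why: Proposed new method: LiN(SiMe3)2 removes a proton from the C4a methylene of 11, the only CH flanked by the ketone and the dienoate, giving an oxonol-type anion whose charge is shared by the C4 oxygen and the lactone carbonyl oxygen; every C–C bond of the chain then has partial double-bond character, so geometrical isomers at the two enol ether double bonds should interconvert. From the conformer with C8a and C4a cis, C4a attacks the lactone carbonyl C8a in a 6-exo-trig Claisen (Dieckmann-type) closure, equally a 6π electrocyclisation of the trienolate, and this closes ring A, the only ring formed. The tetrahedral alkoxide collapses by breaking the C8a–O bond of the lactone, which releases the C2'' alkoxide, and the 6-acylcyclohexa-2,4-dienone loses its doubly activated proton to give the phenoxide, so aromatisation makes the sequence irreversible. The closest known reaction type is the base-mediated Claisen cyclisation of 3,5,7-triketo esters and of 6-(2-oxoalkyl)-4-methoxy-2-pyrones to acylphloroglucinols; an open-chain bis(methyl enol ether) has not been folded in this way. Claisen rather than aldol folding is secured because the C5 and C7 carbonyl groups are masked and the lactone is the only acceptor within reach, while the enone carbonyl is switched off as its own enolate, which also guards against Michael addition. The substitution pattern follows from the chain: the lactone carbonyl oxygen becomes the free C8a hydroxyl, C5 and C7 keep their methyl groups, and C8 already bears C1''. No stereocentre is formed, and the C2''–O bond is not broken, so its configuration is retained.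

Step 8
Reactants: 12 (E)-1-{2-hydroxy-3-[(2S)-2-hydroxy-3-methylbut-3-en-1-yl]-4,6-dimethoxyphenyl}-3-phenylprop-2-en-1-one
Product: 13 (2S)-8-[(2S)-2-hydroxy-3-methylbut-3-en-1-yl]-5,7-dimethoxy-2-phenyl-2,3-dihydro-4H-chromen-4-one
Conditions: quinine- or quinidine-derived 9-epi-thiourea 1-[3,5-bis(trifluoromethyl)phenyl]-3-(6'-methoxycinchonan-9-yl)thiourea (10 mol %, the pseudoenantiomer that delivers the (2S)-flavanone), toluene, 25 °C
Reagents that add atoms: none
Why: Intramolecular oxa-Michael addition (6-endo-trig) of the phenol to the enone under bifunctional amine-thiourea catalysis: the quinuclidine nitrogen activates the phenol, the thiourea binds the enone carbonyl, and the catalyst selects the face of C2, which C2'' five bonds away cannot do. The free side-chain hydroxyl cannot reach the enone, and the two possible products are diastereomers, so the C2 purity can be raised by chromatography or crystallisation.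

## Compound list

1 | (S)-5-oxotetrahydrofuran-2-carboxylic acid | OC(=O)[C@@H]1CCC(=O)O1 | starting material
2 | (S)-5-oxotetrahydrofuran-2-carbonyl chloride (not isolated) | O=C(Cl)[C@@H]1CCC(=O)O1 | intermediate
3 | (S)-5-acetyldihydrofuran-2(3H)-one | CC(=O)[C@@H]1CCC(=O)O1 | intermediate
4 | (S)-5-(prop-1-en-2-yl)dihydrofuran-2(3H)-one | C=C(C)[C@@H]1CCC(=O)O1 | intermediate
5 | methyl (E)-3-methoxybut-2-enoate | CO/C(C)=C/C(=O)OC | starting material
6 | (E)-3-methoxybut-2-enoic acid | CO/C(C)=C/C(=O)O | intermediate
7 | (E)-3-methoxybut-2-enoyl chloride (not isolated) | CO/C(C)=C/C(=O)Cl | intermediate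
8 | (5S)-3-[(E)-3-methoxybut-2-enoyl]-5-(prop-1-en-2-yl)dihydrofuran-2(3H)-one (C3 epimers and enol) | C=C(C)[C@@H]1CC(C(=O)/C=C(\C)OC)C(=O)O1 | intermediate
9 | (3E,5S)-3-[(2E)-1,3-dimethoxybut-2-en-1-ylidene]-5-(prop-1-en-2-yl)dihydrofuran-2(3H)-one | C=C(C)[C@@H]1C/C(=C(OC)/C=C(\C)OC)C(=O)O1 | intermediate
10 | N-methoxy-N-methylcinnamamide | CON(C)C(=O)/C=C/c1ccccc1 | starting material
11 | (3E,5S)-3-[(2E,6E)-1,3-dimethoxy-5-oxo-7-phenylhepta-2,6-dien-1-ylidene]-5-(prop-1-en-2-yl)dihydrofuran-2(3H)-one | C=C(C)[C@@H]1C/C(=C(OC)/C=C(OC)\CC(=O)/C=C/c2ccccc2)C(=O)O1 | intermediate
12 | (E)-1-{2-hydroxy-3-[(2S)-2-hydroxy-3-methylbut-3-en-1-yl]-4,6-dimethoxyphenyl}-3-phenylprop-2-en-1-one | C=C(C)[C@@H](O)Cc1c(OC)cc(OC)c(C(=O)/C=C/c2ccccc2)c1O | intermediate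
13 | (2S)-8-[(2S)-2-hydroxy-3-methylbut-3-en-1-yl]-5,7-dimethoxy-2-phenyl-2,3-dihydro-4H-chromen-4-one | C=C(C)[C@@H](O)Cc1c(OC)cc(OC)c2c1O[C@H](c1ccccc1)CC2=O | target

## Step count and risks

Total step count: 8. Longest linear sequence: 7 steps (1 → 3 → 4 → 8 → 9 → 11 → 12 → 13; steps 1, 2, 4, 5, 6, 7 and 8).

**Step 7 (key step, proposed new method).** The strongly delocalised anion may be too stabilised to attack the donor-deactivated lactone carbonyl, or the enol ether geometries may not equilibrate. Prolonged warming would then lead to intermolecular Michael addition to the styryl ketone or to uncontrolled closure of ring C by the phenoxide. The fallback uses known chemistry only, sets out from 10 and returns at 12; ring A is taken from commercial 3,5-dimethoxyphenol instead of being folded.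
- Protection with MOMCl and iPr2NEt gives 1,3-dimethoxy-5-(methoxymethoxy)benzene F1.
- Directed ortho-lithiation between the acetal and a methoxy group (n-BuLi, THF, 0 °C) and alkylation with prenyl bromide (cat. CuBr·SMe2) gives 1,5-dimethoxy-3-(methoxymethoxy)-2-(3-methylbut-2-en-1-yl)benzene F2.
- Shi epoxidation (KHSO5, with the fructose-derived ketone of the enantiomeric series that delivers the S epoxide) gives (S)-3-[2,4-dimethoxy-6-(methoxymethoxy)benzyl]-2,2-dimethyloxirane F3.
- Epoxide-to-allylic-alcohol isomerisation with Et2Al(tmp) (diethylaluminium 2,2,6,6-tetramethylpiperidide) removes a methyl proton and gives (S)-1-[2,4-dimethoxy-6-(methoxymethoxy)phenyl]-3-methylbut-3-en-2-ol F4.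
- A second ortho-lithiation as the alkoxide (n-BuLi, 2.2 equiv) and addition to 10 gives (E)-1-{3-[(2S)-2-hydroxy-3-methylbut-3-en-1-yl]-4,6-dimethoxy-2-(methoxymethoxy)phenyl}-3-phenylprop-2-en-1-one F5.
- Dilute HCl in MeOH at 25 °C removes the acetal ortho to the ketone and returns the route at 12.

This detour gives up the regiochemical advantage of the folding, since each lithiation has to distinguish ring positions.

**Step 6.** The trienolate may react through its α- or γ-carbon, or add in conjugate fashion to the cinnamoyl unit. The adduct may also collapse before the quench, after which proton transfer to unreacted trienolate and premature folding would follow. The fallback sets out from 9 and returns at 11. The same lithium trienolate is added to cinnamaldehyde at −78 °C; an aldehyde reacts only at the carbonyl and its alkoxide adduct can neither enolise nor fold. This gives (3E,5S)-3-[(2E,6E)-5-hydroxy-1,3-dimethoxy-7-phenylhepta-2,6-dien-1-ylidene]-5-(prop-1-en-2-yl)dihydrofuran-2(3H)-one F6 as both carbinol epimers, and MnO2 in CH2Cl2 oxidises the allylic alcohol to 11.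

**Step 8.** Facial selectivity may be poor, because the chalcone is not activated and its phenol is hydrogen-bonded to the carbonyl. Closure may be slow, and the selectivity may erode through reversible ring opening. The fallback sets out from 12 and returns at 13. Ring C is closed without catalyst control (NaOAc, EtOH, reflux), and 13 is separated from its C2 epimer (2R)-8-[(2S)-2-hydroxy-3-methylbut-3-en-1-yl]-5,7-dimethoxy-2-phenyl-2,3-dihydro-4H-chromen-4-one F7. The two are diastereomers because of C2''. F7 is resubmitted to the same conditions, which epimerise C2 through 12.

**Step 5.** Methylation may occur at the ring carbon or on the lactone oxygen instead of the ketone oxygen. The fallback sets out from 8 and returns at 9, and reverses the order of events so that no ambident enolate meets the methylating agent. The neutral vinylogous ester carbonyl of 8 is alkylated with Me3OBF4 in CH2Cl2 to give the dialkoxyallyl cation salt 1,3-dimethoxy-1-[(5S)-2-oxo-5-(prop-1-en-2-yl)oxolan-3-yl]but-2-en-1-ylium tetrafluoroborate F8. iPr2NEt then removes the ring proton next to the lactone carbonyl to give 9.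

## Further compounds

F1 | step 7 | 1,3-dimethoxy-5-(methoxymethoxy)benzene | COCOc1cc(OC)cc(OC)c1
F2 | step 7 | 1,5-dimethoxy-3-(methoxymethoxy)-2-(3-methylbut-2-en-1-yl)benzene | CC(C)=CCc1c(OC)cc(OC)cc1OCOC
F3 | step 7 | (S)-3-[2,4-dimethoxy-6-(methoxymethoxy)benzyl]-2,2-dimethyloxirane | CC1(C)O[C@H]1Cc1c(OC)cc(OC)cc1OCOC
F4 | step 7 | (S)-1-[2,4-dimethoxy-6-(methoxymethoxy)phenyl]-3-methylbut-3-en-2-ol | C=C(C)[C@@H](O)Cc1c(OC)cc(OC)cc1OCOC
F5 | step 7 | (E)-1-{3-[(2S)-2-hydroxy-3-methylbut-3-en-1-yl]-4,6-dimethoxy-2-(methoxymethoxy)phenyl}-3-phenylprop-2-en-1-one | C=C(C)[C@@H](O)Cc1c(OC)cc(OC)c(C(=O)/C=C/c2ccccc2)c1OCOC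
F6 | step 6 | (3E,5S)-3-[(2E,6E)-5-hydroxy-1,3-dimethoxy-7-phenylhepta-2,6-dien-1-ylidene]-5-(prop-1-en-2-yl)dihydrofuran-2(3H)-one (both carbinol epimers) | C=C(C)[C@@H]1C/C(=C(OC)/C=C(OC)\CC(O)/C=C/c2ccccc2)C(=O)O1
F7 | step 8 | (2R)-8-[(2S)-2-hydroxy-3-methylbut-3-en-1-yl]-5,7-dimethoxy-2-phenyl-2,3-dihydro-4H-chromen-4-one | C=C(C)[C@@H](O)Cc1c(OC)cc(OC)c2c1O[C@@H](c1ccccc1)CC2=O
F8 | step 5 | 1,3-dimethoxy-1-[(5S)-2-oxo-5-(prop-1-en-2-yl)oxolan-3-yl]but-2-en-1-ylium tetrafluoroborate | C=C(C)[C@@H]1CC(C(OC)=CC(C)=[O+]C)C(=O)O1.F[B-](F)(F)F
A1 | alternative 1 | (2S)-8-allyl-5,7-dimethoxyflavanone | C=CCc1c(OC)cc(OC)c2c1O[C@H](c1ccccc1)CC2=O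
A2 | alternative 1 | (S)-3-(2-allyl-3,5-dimethoxyphenoxy)-3-phenylpropanoic acid | C=CCc1c(OC)cc(OC)cc1O[C@H](c1ccccc1)CC(=O)O
A3 | alternative 2 | 8-[(2S)-2-(tert-butyldimethylsilyloxy)-3-methylbut-3-en-1-yl]-5,7-dimethoxyflavone | C=C(C)[C@@H](O[Si](C)(C)C(C)(C)C)Cc1c(OC)cc(OC)c2c1OC(c1ccccc1)=CC2=O
A4 | alternative 2 | 2-iodo-3,5-dimethoxy-6-[(2S)-2-(tert-butyldimethylsilyloxy)-3-methylbut-3-en-1-yl]phenol | C=C(C)[C@@H](O[Si](C)(C)C(C)(C)C)Cc1c(OC)cc(OC)c(I)c1O
A5 | alternative 2 | phenylacetylene | C#Cc1ccccc1
A6 | alternative 3 | (2S)-8-[(2S)-2-(tert-butyldimethylsilyloxy)-3-methylbut-3-en-1-yl]-5,7-dimethoxyflavanone | C=C(C)[C@@H](O[Si](C)(C)C(C)(C)C)Cc1c(OC)cc(OC)c2c1O[C@H](c1ccccc1)CC2=O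
A7 | alternative 3 | 3-[(2S)-2-(tert-butyldimethylsilyloxy)-3-methylbut-3-en-1-yl]-4,6-dimethoxy-2-[(1-phenylethenyl)oxy]benzaldehyde | C=C(C)[C@@H](O[Si](C)(C)C(C)(C)C)Cc1c(OC)cc(OC)c(C=O)c1OC(=C)c1ccccc1
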